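## Retrosynthetic overview

1. The target is reached by acidolysis of a 4-methoxybenzyl (PMB) ester at C17; the preformed butenolide is attached last by a Negishi coupling that makes the C12–C13 bond.
2. The C6–O bond, the 6α stereocentre and the (R)-2-methylbutanoyl group are installed together by a new vinylogous acyloxylation of a dienyl silyl ketene acetal with a mixed diacyl peroxide that carries the chiral acyl group.
3. The Δ7 C17 ester comes from alkoxycarbonylation of a Δ7 enol triflate, made from the 17-nor-8-ketone, itself from ozonolysis of an 8(17)-alkene.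
4. Rings A and B and the C5, C9 and C10 stereocentres are taken intact from (+)-sclareolide, whose lactone ring is opened first; no carbocycle is built.

Assumption: the target is read as drawn, i.e. normal labdane series (5α-H, 9α-H, 10β-methyl), 6α (equatorial) acyloxy group and an (R)-configured 2-methylbutanoate; (+)-sclareolide, (2R)-2-methylbutanoic acid and 3-bromofuran-2(5H)-one are purchased.

## Route

Step 1
Reactants: 1 (+)-sclareolide
Product: 2 13,14,15,16-tetranorlabdane-8α,12-diol
Conditions: LiAlH4, THF, 0 °C → reflux; Fieser work-up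
Reagents that add atoms: none
Why: Hydride reduction of the lactone gives the diol without touching any stereocentre, so C5, C9, C10 and the 8α-oxygen come unchanged from 1.

Step 2
Reactants: 2 13,14,15,16-tetranorlabdane-8α,12-diol
Product: 3 12-(tert-butyldimethylsilyloxy)-13,14,15,16-tetranorlabdan-8α-ol
Conditions: TBSCl, imidazole, DMF, 0 °C → rt
Reagents that add atoms: tert-butyldimethylsilyl chloride (TBSCl), CC(C)(C)[Si](C)(C)Cl
Why: Silyl ether formation is selective for the primary alcohol over the hindered tertiary 8α-ol and blocks cyclisation of the diol to the tetrahydrofuran.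

Step 3
Reactants: 3 12-(tert-butyldimethylsilyloxy)-13,14,15,16-tetranorlabdan-8α-ol
Product: 4 12-(tert-butyldimethylsilyloxy)-13,14,15,16-tetranorlabd-8(17)-ene
Conditions: SOCl2, pyridine, CH2Cl2, −78 °C
Reagents that add atoms: none
Why: In this chlorosulfite E2 dehydration the equatorial 8α leaving group has no anti-periplanar ring hydrogen, so loss of a methyl proton to the exocyclic alkene dominates; minor endocyclic isomers are removed after step 4, where they give much more polar cleavage products.

Step 4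
Reactants: 4 12-(tert-butyldimethylsilyloxy)-13,14,15,16-tetranorlabd-8(17)-ene
Product: 6 12-(tert-butyldimethylsilyloxy)-13,14,15,16,17-pentanorlabdan-8-one, via ozonide 5 (not isolated)
Conditions: O3, CH2Cl2, −78 °C; then PPh3, −78 °C → rt
Reagents that add atoms: ozone, [O-][O+]=O
Why: Ozonolysis with reductive work-up cleaves the 1,1-disubstituted alkene to the 8-ketone, and C9 keeps its favoured equatorial side chain.

Step 5
Reactants: 6 12-(tert-butyldimethylsilyloxy)-13,14,15,16,17-pentanorlabdan-8-one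
Product: 8 12-(tert-butyldimethylsilyloxy)-13,14,15,16,17-pentanorlabd-7-en-8-yl trifluoromethanesulfonate, via lithium enolate 7 (not isolated)
Conditions: LiN(iPr)2, THF, −78 °C; then PhNTf2, −78 → 0 °C
Reagents that add atoms: N-phenylbis(trifluoromethanesulfonimide) (PhNTf2), O=S(=O)(N(c1ccccc1)S(=O)(=O)C(F)(F)F)C(F)(F)F
Why: Kinetic enolate formation at the unhindered C7 methylene, not at the tertiary C9–H next to the quaternary C10, followed by O-triflation gives the Δ7 enol triflate regioselectively and leaves C9 untouched.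

Step 6
Reactants: 8 12-(tert-butyldimethylsilyloxy)-13,14,15,16,17-pentanorlabd-7-en-8-yl trifluoromethanesulfonate
Product: 9 4-methoxybenzyl 12-(tert-butyldimethylsilyloxy)-13,14,15,16-tetranorlabd-7-en-17-oate
Conditions: Pd(OAc)2 (5 mol%), dppf (10 mol%), CO (1 atm), 4-methoxybenzyl alcohol, Et3N, DMF, 60 °C
Reagents that add atoms: carbon monoxide, [C-]#[O+]; 4-methoxybenzyl alcohol, COc1ccc(CO)cc1
Why: Palladium-catalysed alkoxycarbonylation of the enol triflate (oxidative addition, CO insertion, alcoholysis) installs C17 as an acid-labile ester conjugated with the Δ7 double bond.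

Step 7
Reactants: 9 4-methoxybenzyl 12-(tert-butyldimethylsilyloxy)-13,14,15,16-tetranorlabd-7-en-17-oate
Product: 11 17-(4-methoxybenzyloxy)-12,17-bis(tert-butyldimethylsilyloxy)-13,14,15,16-tetranorlabda-6,8(17)-diene, via lithium dienolate 10 (not isolated)
Conditions: LiN(iPr)2, THF/DMPU, −78 °C; then TBSCl, −78 → 0 °C; pentane, filtration, used crude
Reagents that add atoms: tert-butyldimethylsilyl chloride (TBSCl), CC(C)(C)[Si](C)(C)Cl
Why: γ-Deprotonation of the enoate at C6, the only position that gives an extended dienolate, and O-silylation (vinylogous ester enolate trapping) give the dienyl silyl ketene acetal, whose ketene acetal geometry is irrelevant.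

Step 8
Reactants: 12 (2R)-2-methylbutanoic acid
Product: 14 3-chlorobenzoyl (2R)-2-methylbutanoyl peroxide, via acid chloride 13 (not isolated)
Conditions: (COCl)2, DMF (cat.), CH2Cl2, 0 °C → rt; then purified mCPBA, Na2CO3, H2O/Et2O, 0 °C, 30 min; organic layer washed with cold aq NaHCO3 until free of peracid, dried, kept as a cold, titrated solution and never concentrated
Reagents that add atoms: 3-chloroperoxybenzoic acid (mCPBA), O=C(OO)c1cccc(Cl)c1
Why: Base-free acid chloride formation followed by Schotten–Baumann acylation of the peroxycarboxylate anion (an α-effect nucleophile) gives the unsymmetrical diacyl peroxide with the α-stereocentre retained, because neither stage passes through a ketene or an enolisable acylammonium species.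

Step 9
Reactants: 11 17-(4-methoxybenzyloxy)-12,17-bis(tert-butyldimethylsilyloxy)-13,14,15,16-tetranorlabda-6,8(17)-diene; 14 3-chlorobenzoyl (2R)-2-methylbutanoyl peroxide
Product: 15 4-methoxybenzyl 6α-[(2R)-2-methylbutanoyloxy]-12-(tert-butyldimethylsilyloxy)-13,14,15,16-tetranorlabd-7-en-17-oate
Conditions: 14 (1.5 equiv, cold solution), 2,6-lutidine (0.2 equiv), CH2Cl2, −40 → 0 °C; then aq Na2S2O3/NaHCO3
Reagents that add atoms: none
Why: Proposed new method: a vinylogous electrophilic acyloxylation in which the γ-carbon C6 of the neutral silyl dienolate (electronically preferred and far less hindered than the fully substituted α-carbon C8) attacks the O–O σ* orbital of the mixed diacyl peroxide at the oxygen bearing the aliphatic acyl group, because that SN2-type displacement expels the better nucleofuge 3-chlorobenzoate, and does so from the α face, anti to the axial 4β- and 10β-methyl groups, while the expelled 3-chlorobenzoate removes the silyl group and restores the conjugated ester, so that the C6–O bond, the 6α stereocentre and the intact (R)-acyl group arrive in one operation; the closest known reaction types are the α-benzoyloxylation of enamines and silyl enol ethers with dibenzoyl peroxide and the γ-hydroxylation of silyl dienol ethers with peracids (vinylogous Rubottom oxidation).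

Step 10
Reactants: 15 4-methoxybenzyl 6α-[(2R)-2-methylbutanoyloxy]-12-(tert-butyldimethylsilyloxy)-13,14,15,16-tetranorlabd-7-en-17-oate
Product: 16 4-methoxybenzyl 12-hydroxy-6α-[(2R)-2-methylbutanoyloxy]-13,14,15,16-tetranorlabd-7-en-17-oate
Conditions: HF·pyridine, pyridine, THF, 0 °C → rt
Reagents that add atoms: none
Why: Buffered fluoride desilylation removes the primary silyl ether and leaves both esters and the allylic C6 centre intact.

Step 11
Reactants: 16 4-methoxybenzyl 12-hydroxy-6α-[(2R)-2-methylbutanoyloxy]-13,14,15,16-tetranorlabd-7-en-17-oate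
Product: 17 4-methoxybenzyl 12-iodo-6α-[(2R)-2-methylbutanoyloxy]-13,14,15,16-tetranorlabd-7-en-17-oate
Conditions: I2, PPh3, imidazole, CH2Cl2, 0 °C → rt
Reagents that add atoms: iodine, II
Why: Appel-type iodination converts the primary alcohol to the iodide by SN2 displacement of the alkoxyphosphonium ion under neutral conditions.

Step 12
Reactants: 17 4-methoxybenzyl 12-iodo-6α-[(2R)-2-methylbutanoyloxy]-13,14,15,16-tetranorlabd-7-en-17-oate; 18 3-bromofuran-2(5H)-one
Product: 20 4-methoxybenzyl 6α-[(2R)-2-methylbutanoyloxy]labda-7,13-dien-16,15-olid-17-oate, via alkylzinc iodide 19 (not isolated)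
Conditions: Zn dust (activated with 1,2-dibromoethane/TMSCl), LiCl, THF, 35 °C; then 18, PdCl2(dppf) (5 mol%), THF/DMA, 40 °C
Reagents that add atoms: none
Why: LiCl-assisted zinc insertion into the primary C–I bond tolerates esters, and the Negishi sp3–sp2 cross-coupling with the α-bromobutenolide forms the C12–C13 bond under base-free conditions that the butenolide, both esters and all stereocentres survive.

Step 13
Reactants: 20 4-methoxybenzyl 6α-[(2R)-2-methylbutanoyloxy]labda-7,13-dien-16,15-olid-17-oate
Product: 21 6α-[(2R)-2-methylbutanoyloxy]labda-7,13-dien-16,15-olid-17-oic acid (CNP0150853.1)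
Conditions: TFA, anisole, CH2Cl2, 0 °C
Reagents that add atoms: none
Why: Acidolysis of the 4-methoxybenzyl ester (SN1 cleavage with the benzylic cation trapped by anisole) frees the C17 acid, while the deactivated allylic C6 ester, the butenolide and every stereocentre are unaffected.

## Compound list

1 | (+)-sclareolide, (3aR,5aS,9aS,9bR)-3a,6,6,9a-tetramethyldecahydronaphtho[2,1-b]furan-2(1H)-one (8α-O, 8β-Me, 9α-H, 5α-H, 10β-Me) | C1C[C@@]3(C)OC(=O)C[C@@H]3[C@@]2(C)CCCC(C)(C)[C@H]12 | starting material
2 | 13,14,15,16-tetranorlabdane-8α,12-diol (8β-methyl) | C1C[C@@](C)(O)[C@H](CCO)[C@@]2(C)CCCC(C)(C)[C@H]12 | intermediate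
3 | 12-(tert-butyldimethylsilyloxy)-13,14,15,16-tetranorlabdan-8α-ol | C1C[C@@](C)(O)[C@H](CCO[Si](C)(C)C(C)(C)C)[C@@]2(C)CCCC(C)(C)[C@H]12 | intermediate
4 | 12-(tert-butyldimethylsilyloxy)-13,14,15,16-tetranorlabd-8(17)-ene | C1CC(=C)[C@H](CCO[Si](C)(C)C(C)(C)C)[C@@]2(C)CCCC(C)(C)[C@H]12 | intermediate
5 | secondary ozonide of 4 (spiro-1,2,4-trioxolane at C8, spiro configuration undefined) | C1CC3(OCOO3)[C@H](CCO[Si](C)(C)C(C)(C)C)[C@@]2(C)CCCC(C)(C)[C@H]12 | intermediate
6 | 12-(tert-butyldimethylsilyloxy)-13,14,15,16,17-pentanorlabdan-8-one | C1CC(=O)[C@H](CCO[Si](C)(C)C(C)(C)C)[C@@]2(C)CCCC(C)(C)[C@H]12 | intermediate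
7 | lithium Δ7-enolate of 6 | C1C=C(O[Li])[C@H](CCO[Si](C)(C)C(C)(C)C)[C@@]2(C)CCCC(C)(C)[C@H]12 | intermediate
8 | 12-(tert-butyldimethylsilyloxy)-13,14,15,16,17-pentanorlabd-7-en-8-yl trifluoromethanesulfonate | C1C=C(OS(=O)(=O)C(F)(F)F)[C@H](CCO[Si](C)(C)C(C)(C)C)[C@@]2(C)CCCC(C)(C)[C@H]12 | intermediate
9 | 4-methoxybenzyl 12-(tert-butyldimethylsilyloxy)-13,14,15,16-tetranorlabd-7-en-17-oate | C1C=C(C(=O)OCc3ccc(OC)cc3)[C@H](CCO[Si](C)(C)C(C)(C)C)[C@@]2(C)CCCC(C)(C)[C@H]12 | intermediate
10 | lithium 6,8(17)-dienolate of 9 | C1=CC(=C(O[Li])OCc3ccc(OC)cc3)[C@H](CCO[Si](C)(C)C(C)(C)C)[C@@]2(C)CCCC(C)(C)[C@H]12 | intermediate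
11 | 17-(4-methoxybenzyloxy)-12,17-bis(tert-butyldimethylsilyloxy)-13,14,15,16-tetranorlabda-6,8(17)-diene (dienyl silyl ketene acetal, ketene acetal geometry unassigned) | C1=CC(=C(OCc3ccc(OC)cc3)O[Si](C)(C)C(C)(C)C)[C@H](CCO[Si](C)(C)C(C)(C)C)[C@@]2(C)CCCC(C)(C)[C@H]12 | intermediate
12 | (2R)-2-methylbutanoic acid | CC[C@@H](C)C(=O)O | starting material
13 | (2R)-2-methylbutanoyl chloride | CC[C@@H](C)C(=O)Cl | intermediate
14 | 3-chlorobenzoyl (2R)-2-methylbutanoyl peroxide | CC[C@@H](C)C(=O)OOC(=O)c1cccc(Cl)c1 | intermediate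
15 | 4-methoxybenzyl 6α-[(2R)-2-methylbutanoyloxy]-12-(tert-butyldimethylsilyloxy)-13,14,15,16-tetranorlabd-7-en-17-oate | CC[C@@H](C)C(=O)O[C@H]1C=C(C(=O)OCc3ccc(OC)cc3)[C@H](CCO[Si](C)(C)C(C)(C)C)[C@@]2(C)CCCC(C)(C)[C@H]12 | intermediate
16 | 4-methoxybenzyl 12-hydroxy-6α-[(2R)-2-methylbutanoyloxy]-13,14,15,16-tetranorlabd-7-en-17-oate | CC[C@@H](C)C(=O)O[C@H]1C=C(C(=O)OCc3ccc(OC)cc3)[C@H](CCO)[C@@]2(C)CCCC(C)(C)[C@H]12 | intermediate
17 | 4-methoxybenzyl 12-iodo-6α-[(2R)-2-methylbutanoyloxy]-13,14,15,16-tetranorlabd-7-en-17-oate | CC[C@@H](C)C(=O)O[C@H]1C=C(C(=O)OCc3ccc(OC)cc3)[C@H](CCI)[C@@]2(C)CCCC(C)(C)[C@H]12 | intermediate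
18 | 3-bromofuran-2(5H)-one | O=C1OCC=C1Br | starting material
19 | alkylzinc iodide from 17 (C12–ZnI) | CC[C@@H](C)C(=O)O[C@H]1C=C(C(=O)OCc3ccc(OC)cc3)[C@H](CC[Zn]I)[C@@]2(C)CCCC(C)(C)[C@H]12 | intermediate
20 | 4-methoxybenzyl 6α-[(2R)-2-methylbutanoyloxy]labda-7,13-dien-16,15-olid-17-oate | CC[C@@H](C)C(=O)O[C@H]1C=C(C(=O)OCc3ccc(OC)cc3)[C@H](CCC4=CCOC4=O)[C@@]2(C)CCCC(C)(C)[C@H]12 | intermediate
21 | 6α-[(2R)-2-methylbutanoyloxy]labda-7,13-dien-16,15-olid-17-oic acid (CNP0150853.1) | CC[C@@H](C)C(=O)O[C@H]1C=C(C(=O)O)[C@H](CCC2=CCOC2=O)[C@@]2(C)CCCC(C)(C)[C@H]12 | target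

## Step count and risk assessment

Total step count: 13 (12 on the main line plus 1 for the peroxide reagent).
Longest linear sequence: 12 steps (steps 1–7 and 9–13, from 1 to 21).

The three steps most likely to fail:

**Step 9 (proposed new method).** The risks are attack at the α-carbon C8, transfer of the 3-chlorobenzoyloxy group in place of the 2-methylbutanoyloxy group, single-electron pathways that lead to decarboxylation of the acyloxy fragment, carboxy-inversion of the α-branched mixed peroxide, and insufficient facial selectivity at C6. The fallback uses known chemistry, sets out from 11 and comes back at 15. Vinylogous Rubottom oxidation of 11 with dimethyldioxirane (acetone/CH2Cl2, −78 °C, then aqueous NaHCO3 work-up, which removes the silyl group from the ester oxygen) attacks C6 from the α face and gives the 6α-hydroxy enoate F3. Steglich esterification of F3 with acid 12 (EDC·HCl, DMAP, CH2Cl2, 0 °C → rt) then gives 15.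

**Step 7.** The stereoelectronically aligned 6β-hydrogen lies under the two axial methyl groups, so γ-deprotonation may be slow or may be overtaken by amide addition to the enoate. The fallback sets out from 9 and comes back at 15, so that 10, 11 and step 9 are bypassed. Allylic oxidation of 9 at C6 with Rh2(cap)4 (1 mol%) and tert-butyl hydroperoxide (K2CO3, CH2Cl2, rt) gives the 6-oxo enoate F1. Luche reduction (NaBH4, CeCl3·7H2O, MeOH, −40 °C) delivers hydride from the open α face and gives the 6β-allylic alcohol F2. Mitsunobu esterification of F2 with acid 12 (PPh3, DIAD, toluene, 0 °C → rt) inverts C6 and gives 15. This Mitsunobu step on a hindered axial alcohol is itself uncertain, with elimination to the 5,7-diene as the likely side reaction.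

**Step 12.** Zinc insertion may be slowed by the nearby esters, and zerovalent palladium could in principle ionise the allylic C6 ester or give β-hydride elimination. The fallback sets out from 17 and comes back at 20. Alkylation of the sodium enolate of 3-(phenylsulfanyl)oxolan-2-one (O=C1OCCC1Sc1ccccc1; NaH, THF/DMF, 0 °C → rt) with 17 gives the α-(phenylsulfanyl) lactone F4 as both C13 epimers. Oxidation with mCPBA (CH2Cl2, −78 °C) gives the sulfoxide F5. Thermolysis (toluene, CaCO3, 110 °C) then effects syn-elimination toward the ring methylene and gives the endocyclic butenolide 20.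

Further compounds
F1 | step 7 | 4-methoxybenzyl 12-(tert-butyldimethylsilyloxy)-6-oxo-13,14,15,16-tetranorlabd-7-en-17-oate | O=C1C=C(C(=O)OCc3ccc(OC)cc3)[C@H](CCO[Si](C)(C)C(C)(C)C)[C@@]2(C)CCCC(C)(C)[C@H]12
F2 | step 7 | 4-methoxybenzyl 6β-hydroxy-12-(tert-butyldimethylsilyloxy)-13,14,15,16-tetranorlabd-7-en-17-oate | O[C@@H]1C=C(C(=O)OCc3ccc(OC)cc3)[C@H](CCO[Si](C)(C)C(C)(C)C)[C@@]2(C)CCCC(C)(C)[C@H]12
F3 | step 9 | 4-methoxybenzyl 6α-hydroxy-12-(tert-butyldimethylsilyloxy)-13,14,15,16-tetranorlabd-7-en-17-oate | O[C@H]1C=C(C(=O)OCc3ccc(OC)cc3)[C@H](CCO[Si](C)(C)C(C)(C)C)[C@@]2(C)CCCC(C)(C)[C@H]12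
F4 | step 12 | 4-methoxybenzyl 6α-[(2R)-2-methylbutanoyloxy]-13-(phenylsulfanyl)labd-7-en-16,15-olid-17-oate (both C13 epimers) | CC[C@@H](C)C(=O)O[C@H]1C=C(C(=O)OCc3ccc(OC)cc3)[C@H](CCC4(Sc5ccccc5)CCOC4=O)[C@@]2(C)CCCC(C)(C)[C@H]12
F5 | step 12 | 4-methoxybenzyl 6α-[(2R)-2-methylbutanoyloxy]-13-(phenylsulfinyl)labd-7-en-16,15-olid-17-oate (mixture of diastereomers) | CC[C@@H](C)C(=O)O[C@H]1C=C(C(=O)OCc3ccc(OC)cc3)[C@H](CCC4(S(=O)c5ccccc5)CCOC4=O)[C@@]2(C)CCCC(C)(C)[C@H]12
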